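**Compound numbers used throughout** (fixed by order of appearance in the steps; flavanone numbering O1, C2, C3, C4, C4a, C5–C8, C8a, primed locants for ring B; "geranyl" = (2E)-3,7-dimethylocta-2,6-dien-1-yl; MOM = methoxymethyl)

1 phloroglucinol · 2 3,5-bis(MOM-oxy)phenol · 3 its TIPS ether · 4 geranyl bromide · 5 aryllithium from 3 · 6 arylcopper from 5 · 7 4-geranyl TIPS ether · 8 4-geranyl-3,5-bis(MOM-oxy)phenol · 9 2-bromo derivative of 8 · 10 3,5-dihydroxybenzoic acid · 11 MOM ester of 12 · 12 3,5-bis(MOM-oxy)benzoic acid · 13 aryl benzoate from 9 and 12 · 14 bromoaryl 1-arylvinyl ether · 15 aryllithium from 14 · 16 aldehyde (substrate of the key step) · 17 (2S)-tetrakis-MOM flavanone · 18 schizolaenone C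

## Analysis of the target

Schizolaenone C (18) is a flavanone: a benzo ring A (C4a, C5–C8, C8a) is fused to a dihydropyranone ring C (O1, C2, C3, C4), which carries a 3,5-dihydroxyphenyl ring B at C2. Ring A is a fully differentiated phloroglucinol, with O1 on C8a, free hydroxyls on C5 and C7, the ketone carbon C4 on C4a and an (E)-geranyl chain on C6, so only C8 bears hydrogen. C2 is the only stereocentre (S), so there is no second centre to relay from. It sits β to the ketone and on the ring oxygen, and base opens ring C by a retro-oxa-Michael reaction to a 2',6'-dihydroxychalcone. That opening racemises C2 and, on reclosure through the other phenol, moves the chain from C6 to C8. The geranyl chain brings two trisubstituted alkenes, which rule out hydrogenolysis, strong electrophiles and strong acid (cyclisation onto the C5 or C7 hydroxyl). The difficulty is therefore to set an isolated, base-labile stereocentre, to keep the 6-substitution unambiguous, and to do both with the chain in place. The feature used is that C4 is an aryl ketone carbon on C4a while C2–C3 is a two-carbon unit hanging from O1. Ring C is then the formal adduct of an aromatic aldehyde C–H bond across a 1-arylvinyl ether on O1, so C3–C4 and C2–H can form together and C2 is set in the same event.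

## Retrosynthetic reasoning

**18 ⇒ 17 (four O–CH2OMe bonds).** All four phenols are masked as MOM ethers. They are removed by acid, which does not open ring C, so the finished stereocentre never has to meet base or fluoride. On ring A the same groups later steer the metalation that places the chain.

**17 ⇒ 16 (C3–C4 and C2–H).** Ring C is opened at the acyl–CH2 bond, with the C2 hydrogen returned to the formyl group, which leads to aldehyde 16, a salicylaldehyde whose phenol oxygen carries a 1-arylvinyl group. The O1–C2 bond is not chosen because its formation (oxa-Michael closure of a chalcone) is reversible and is the racemisation pathway itself. The C2–C1' bond is not chosen because it would need a chromone and an aryl-metal reagent, a longer construction. The forward reaction must add the aldehyde C–H across a 1,1-disubstituted enol ether in the endo sense and select one alkene face. O1 cannot hold rhodium while its own vinyl group is bound to the metal; the donor that can stabilise the acyl hydride is the acetal oxygen on the other ortho position of the formyl group.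

**16 ⇒ 14 (C4a–CHO).** The formyl group is traced to a bromine atom in 14 and is introduced by halogen–lithium exchange. Direct deprotonation of the arene is avoided because the ring B carbon between its two acetal oxygens and the benzylic–allylic CH2 of the chain would compete. The aldehyde cannot be carried from an earlier stage because the titanium methylidene of the next disconnection would attack it.

**14 ⇒ 13 (the C3 methylene).** The enol ether is the methylenation product of aryl ester 13. This turns the difficult O1–C2 bond into an ordinary ester C–O bond and brings in C2 and ring B as a benzoate.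

**13 ⇒ 9 + 12 (ester C–O).** Ring A phenol 9 and ring B acid 12 are joined by esterification, the one convergent step. Acid 12 comes from 10 by exhaustive alkylation and saponification of the ester.

**9 ⇒ 8 (C–Br).** Phenol 8 is symmetric, its para position is occupied by the chain, and its two ortho positions are equivalent, so an electrophilic bromination has only one possible site. The forward step has to beat reaction at the chain alkenes.

**8 ⇒ 7 ⇒ 3 + 4 (aryl–geranyl bond).** The chain is attached at the carbon between the two MOM-oxygens of 3 by directed lithiation and allylation with 4. The ring is symmetric and the chain enters para to the oxygen that becomes O1, so the 6- versus 8-geranyl problem does not arise. The bulky silyl ether on that oxygen keeps the base away from its flanks and is removed afterwards.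

**3 ⇒ 2 ⇒ 1.** Two of the three equivalent hydroxyls of 1 are protected as MOM ethers and the third as the silyl ether.

## Alternatives that were turned down

**Alternative 1:** Ring A is dismantled instead of ring C, at C8–C8a, C5–C6, C7–C8 and C4a–C5, so that the arene would be grown onto an intact, enantiopure dihydropyranone.
- Forward step: irradiation of diazo ketone A2 would cause a Wolff rearrangement to a vinylketene, which adds the geranyl-substituted siloxyalkyne A3. Four-electron opening of the cyclobutenone and six-electron closure of the dienylketene (Danheiser benzannulation) would give flavanone A1.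
- For: the polarity of the ynol ether fixes the chain at C6 and delivers the two ring A oxygens already differentiated. C2 would come from an established asymmetric hetero-Diels–Alder reaction, which is a firmer basis for the stereocentre than the chosen step.
- Against: A2 is itself an enone chromophore with its stereocentre β to the carbonyl, and it would have to survive light and heat. The dienylketene carries the chain next to the ketene carbon, where the 2,3-alkene is placed for an intramolecular ketene–alkene [2+2] addition. A3 has a CH2 between an alkyne and an alkene and isomerises easily to an allene. A2 needs a 6-acyl dihydropyranone and A3 a multistep ynol ether synthesis, so the route would be clearly longer than eleven steps.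
- Comparison: the chosen route gives up the precedented source of chirality. In return it builds ring A from a symmetric arene with no ketene or photochemical stage near the chain and is several steps shorter.

**Alternative 2:** The O1–C8a bond is cut.
- Forward step: zerovalent palladium, formed from Pd(OAc)2 and a bulky di-tert-butyl biaryl phosphine, would insert into the aryl triflate of diol A5, and the C2 alkoxide would be arylated to give flavan-4-ol A4 with retention at C2. The C4 alcohol would then be oxidised.
- For: intramolecular palladium-catalysed etherification to chromans is known, C2 is set by reliable carbonyl chemistry and is not touched in the ring closure, and no flavanone exists until a neutral oxidation at the end. On precedent for the ring-forming step this alternative is stronger.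
- Against: A5 needs two stereocentres, one of which is then destroyed. Its ring A must carry a triflate, two acetals, the chain and the carbinol carbon, which costs more steps than the pattern used here. The palladium alkoxide of a secondary benzylic alcohol can undergo β-hydride elimination. The electron-rich, ortho-substituted triflate is slow in oxidative addition and open to S–O cleavage by alkoxide. The doubly ortho-oxygenated benzylic C4 alcohol ionises easily.
- Comparison: the chosen route reaches the ketone oxidation level and the stereocentre in one atom-economic isomerisation, with no redox detour and no superfluous stereocentre. The price is an untested step.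

**Alternative 3:** The C2–C3 bond is cut.
- Forward step: a chiral divalent-rhodium dimer of the type Rh2(PTTL)4 (enantiomer as required for the 2S product) would convert diazo ketone A7 into a carbenoid at C3, which inserts into one enantiotopic benzylic C–H bond of the O1 benzyl ether to give flavanone A6.
- For: like the chosen route it closes ring C and sets C2 in one step from an achiral precursor, and carbenoid C–H insertion next to an ether oxygen to give chromanones is an established reaction type. On precedent it is stronger.
- Against: the carbenoid can attack O1 first, giving a five-membered oxonium ylide and, after a [1,2]-benzyl shift, a 2-benzylbenzofuranone. It is also an electrophile for the electron-rich trisubstituted alkenes of the chain (cyclopropanation) and for ring B. A six-membered insertion is less favoured than the usual five-membered one. The diazo ketone has to be made from a hindered 2,6-dioxygenated benzoic acid bearing silyl ethers.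
- Comparison: the step count is similar. The chosen route avoids a free carbenoid next to the geranyl chain, since acyl and hydride rhodium intermediates are far less reactive towards remote trisubstituted alkenes, and the ylide pathway has no counterpart.

Key step: step 10

Assumption: the sense of induction of the chiral bisphosphine in step 10 cannot be derived for this new substrate class; DTBM-SEGPHOS is used as the enantiomer that favours the 2S product.

## Route

Step 1
Reactants: 1 phloroglucinol
Product: 2 3,5-bis(methoxymethoxy)phenol
Conditions: MOMCl (2.0 equiv), i-Pr2NEt, DMF, 0 °C to rt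
Reagents that add atoms: chloromethyl methyl ether, COCCl
Why: O-alkylation of phenols with an α-chloro ether; because the triol is threefold symmetric, partial protection can give only one bis-ether, which should be separable from the mono- and tris-ethers by chromatography.

Step 2
Reactants: 2 3,5-bis(methoxymethoxy)phenol
Product: 3 [3,5-bis(methoxymethoxy)phenoxy]triisopropylsilane
Conditions: TIPSCl, imidazole, DMF, rt
Reagents that add atoms: chlorotriisopropylsilane, CC(C)[Si](Cl)(C(C)C)C(C)C
Why: Standard silylation of a phenol; the bulky silyl ether masks the future O1 and shields both neighbouring ring positions from the base of step 3.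

Step 3
Reactants: 3 [3,5-bis(methoxymethoxy)phenoxy]triisopropylsilane; 4 geranyl bromide [(2E)-1-bromo-3,7-dimethylocta-2,6-diene]
Product: 7 {4-[(2E)-3,7-dimethylocta-2,6-dien-1-yl]-3,5-bis(methoxymethoxy)phenoxy}triisopropylsilane, via aryllithium 5 (not isolated), via arylcopper 6 (not isolated)
Conditions: n-BuLi, THF, 0 °C; CuI, −40 °C; 4, −40 °C to rt
Reagents that add atoms: none
Why: Directed ortho-metalation at the only carbon flanked by two coordinating MOM groups, then transmetalation to copper and SN2 allylation, which should keep the primary attachment and the E geometry of the geranyl unit.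

Step 4
Reactants: 7 {4-geranyl-3,5-bis(methoxymethoxy)phenoxy}triisopropylsilane
Product: 8 4-[(2E)-3,7-dimethylocta-2,6-dien-1-yl]-3,5-bis(methoxymethoxy)phenol
Conditions: TBAF, THF, 0 °C
Reagents that add atoms: none
Why: Fluoride cleavage of an aryl silyl ether, driven by the Si–F bond; acetals and alkenes are inert to it.

Step 5
Reactants: 8 4-geranyl-3,5-bis(methoxymethoxy)phenol
Product: 9 2-bromo-4-[(2E)-3,7-dimethylocta-2,6-dien-1-yl]-3,5-bis(methoxymethoxy)phenol
Conditions: NBS (1.0 equiv), i-Pr2NH (10 mol%), CH2Cl2, −78 °C
Reagents that add atoms: N-bromosuccinimide, O=C1CCC(=O)N1Br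
Why: Electrophilic aromatic bromination of a phloroglucinol-type phenol whose para position is blocked and whose two ortho positions are equivalent; the amine delivers bromine ortho to the hydroxyl, and at low temperature the triply oxygen-activated ring should react faster than the chain alkenes.

Step 6
Reactants: 10 3,5-dihydroxybenzoic acid
Product: 12 3,5-bis(methoxymethoxy)benzoic acid, via methoxymethyl ester 11 (not isolated)
Conditions: MOMCl (3.5 equiv), i-Pr2NEt, CH2Cl2, 0 °C to rt; then LiOH, THF–MeOH–H2O, rt; 1 M HCl to pH 4, 0 °C
Reagents that add atoms: chloromethyl methyl ether, COCCl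
Why: Exhaustive alkylation gives the MOM ester bis-ether; saponification removes only the ester, since aryl MOM ethers are stable to base.

Step 7
Reactants: 9 2-bromo-4-geranyl-3,5-bis(methoxymethoxy)phenol; 12 3,5-bis(methoxymethoxy)benzoic acid
Product: 13 2-bromo-4-[(2E)-3,7-dimethylocta-2,6-dien-1-yl]-3,5-bis(methoxymethoxy)phenyl 3,5-bis(methoxymethoxy)benzoate
Conditions: EDC·HCl, DMAP, CH2Cl2, 0 °C to rt
Reagents that add atoms: none
Why: Steglich esterification; the acylpyridinium intermediate acylates the moderately hindered phenol under neutral conditions that spare the acetals.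

Step 8
Reactants: 13 2-bromo-4-geranyl-3,5-bis(methoxymethoxy)phenyl 3,5-bis(methoxymethoxy)benzoate
Product: 14 1-{1-[2-bromo-4-geranyl-3,5-bis(methoxymethoxy)phenoxy]ethenyl}-3,5-bis(methoxymethoxy)benzene
Conditions: Cp2TiMe2 (3 equiv), toluene–THF, 65 °C, dark; filtration through basic alumina
Reagents that add atoms: dimethyltitanocene, [CH3-].[CH3-].[Ti+4].c1cc[cH-]c1.c1cc[cH-]c1
Why: Petasis methylenation: loss of methane gives Cp2Ti=CH2, which adds to the ester carbonyl and cycloreverts to the enol ether; aryl benzoates are established substrates, and the non-acidic reagent should tolerate acetals, the aryl bromide and the trisubstituted alkenes.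

Step 9
Reactants: 14 1-{1-[2-bromo-4-geranyl-3,5-bis(methoxymethoxy)phenoxy]ethenyl}-3,5-bis(methoxymethoxy)benzene
Product: 16 2-({1-[3,5-bis(methoxymethoxy)phenyl]ethenyl}oxy)-5-[(2E)-3,7-dimethylocta-2,6-dien-1-yl]-4,6-bis(methoxymethoxy)benzaldehyde, via aryllithium 15 (not isolated)
Conditions: n-BuLi (1.05 equiv), THF, −78 °C; DMF, −78 to 0 °C; H2O
Reagents that add atoms: N,N-dimethylformamide, CN(C)C=O
Why: Bromine–lithium exchange at −78 °C is faster than any deprotonation (ring B, chain CH2), so the formyl group enters exactly where bromine stood; the hemiaminal alkoxide gives the aldehyde on aqueous work-up (Bouveault formylation).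

Step 10
Reactants: 16 2-({1-[3,5-bis(methoxymethoxy)phenyl]ethenyl}oxy)-5-geranyl-4,6-bis(methoxymethoxy)benzaldehyde
Product: 17 (2S)-2-[3,5-bis(methoxymethoxy)phenyl]-6-[(2E)-3,7-dimethylocta-2,6-dien-1-yl]-5,7-bis(methoxymethoxy)-2,3-dihydro-4H-chromen-4-one
Conditions: [Rh(cod)2]BF4 (5 mol%), DTBM-SEGPHOS (5.5 mol%; the antipode that furnishes the 2S configuration), pre-activated under H2 then purged with Ar; ClCH2CH2Cl, 60 °C
Reagents that add atoms: none
Why: Proposed new method: oxidative addition of the formyl C–H bond of 16 to the cationic monovalent rhodium bisphosphine complex should give an acyl hydride of trivalent rhodium to which the tethered 1-arylvinyl ether binds; insertion of the alkene into Rh–H puts hydrogen on the aryl- and oxygen-bearing carbon (C2) and rhodium on the terminal CH2 (C3), and C–C reductive elimination from the seven-membered acyl alkyl rhodacycle forms C3–C4 and releases 17. The closest known reaction type is the rhodium-catalysed enantioselective intramolecular hydroacylation of 1,1-disubstituted alkenes (4-substituted pent-4-enals, ortho-(2-substituted allyl)benzaldehydes), of which 16 is the oxygen-tethered analogue; an enol ether has not been shown as the acceptor. Ring C closes in a 6-endo-trig mode. The C2 stereocentre is set under catalyst control in the hydride insertion, where the chiral bisphosphine selects the enol ether face. The step needs endo over exo closure, hydroacylation over decarbonylation, and no reaction at the chain alkenes: the 5-exo path would end in reductive elimination at a fully substituted carbon and its insertion is reversible, the acetal oxygen ortho to the acyl group can occupy the site needed for CO extrusion, and the trisubstituted chain alkenes are remote and poor ligands. Because the stereocentre forms under neutral, aprotic conditions, the retro-oxa-Michael route to racemisation is not opened.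

Step 11
Reactants: 17 (2S)-6-geranyl-5,7,3',5'-tetrakis(methoxymethoxy)flavanone
Product: 18 schizolaenone C, (2S)-2-(3,5-dihydroxyphenyl)-6-[(2E)-3,7-dimethylocta-2,6-dien-1-yl]-5,7-dihydroxy-2,3-dihydro-4H-chromen-4-one
Conditions: HCl (about 1 M, from AcCl in MeOH), MeOH–THF, 40 °C
Reagents that add atoms: none
Why: Acid-catalysed acetal exchange transfers the four methoxymethyl groups to methanol; acid does not open ring C, so C2 should keep its configuration, and the mild temperature is chosen to spare the geranyl chain.

## Compound list

1 | phloroglucinol (benzene-1,3,5-triol) | Oc1cc(O)cc(O)c1 | starting material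
2 | 3,5-bis(methoxymethoxy)phenol | COCOc1cc(O)cc(OCOC)c1 | intermediate
3 | [3,5-bis(methoxymethoxy)phenoxy]triisopropylsilane | COCOc1cc(OCOC)cc(O[Si](C(C)C)(C(C)C)C(C)C)c1 | intermediate
4 | geranyl bromide, (2E)-1-bromo-3,7-dimethylocta-2,6-diene | CC(C)=CCC/C(C)=C/CBr | starting material
5 | {2,6-bis(methoxymethoxy)-4-[(triisopropylsilyl)oxy]phenyl}lithium (not isolated) | [Li]c1c(OCOC)cc(O[Si](C(C)C)(C(C)C)C(C)C)cc1OCOC | intermediate
6 | {2,6-bis(methoxymethoxy)-4-[(triisopropylsilyl)oxy]phenyl}copper (not isolated) | [Cu]c1c(OCOC)cc(O[Si](C(C)C)(C(C)C)C(C)C)cc1OCOC | intermediate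
7 | {4-[(2E)-3,7-dimethylocta-2,6-dien-1-yl]-3,5-bis(methoxymethoxy)phenoxy}triisopropylsilane | CC(C)=CCC/C(C)=C/Cc1c(OCOC)cc(O[Si](C(C)C)(C(C)C)C(C)C)cc1OCOC | intermediate
8 | 4-[(2E)-3,7-dimethylocta-2,6-dien-1-yl]-3,5-bis(methoxymethoxy)phenol | CC(C)=CCC/C(C)=C/Cc1c(OCOC)cc(O)cc1OCOC | intermediate
9 | 2-bromo-4-[(2E)-3,7-dimethylocta-2,6-dien-1-yl]-3,5-bis(methoxymethoxy)phenol | CC(C)=CCC/C(C)=C/Cc1c(OCOC)cc(O)c(Br)c1OCOC | intermediate
10 | 3,5-dihydroxybenzoic acid | O=C(O)c1cc(O)cc(O)c1 | starting material
11 | methoxymethyl 3,5-bis(methoxymethoxy)benzoate (not isolated) | COCOC(=O)c1cc(OCOC)cc(OCOC)c1 | intermediate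
12 | 3,5-bis(methoxymethoxy)benzoic acid | COCOc1cc(OCOC)cc(C(=O)O)c1 | intermediate
13 | 2-bromo-4-[(2E)-3,7-dimethylocta-2,6-dien-1-yl]-3,5-bis(methoxymethoxy)phenyl 3,5-bis(methoxymethoxy)benzoate | CC(C)=CCC/C(C)=C/Cc1c(OCOC)cc(OC(=O)c2cc(OCOC)cc(OCOC)c2)c(Br)c1OCOC | intermediate
14 | 1-{1-[2-bromo-4-[(2E)-3,7-dimethylocta-2,6-dien-1-yl]-3,5-bis(methoxymethoxy)phenoxy]ethenyl}-3,5-bis(methoxymethoxy)benzene | CC(C)=CCC/C(C)=C/Cc1c(OCOC)cc(OC(=C)c2cc(OCOC)cc(OCOC)c2)c(Br)c1OCOC | intermediate
15 | {2-({1-[3,5-bis(methoxymethoxy)phenyl]ethenyl}oxy)-5-geranyl-4,6-bis(methoxymethoxy)phenyl}lithium (not isolated) | CC(C)=CCC/C(C)=C/Cc1c(OCOC)cc(OC(=C)c2cc(OCOC)cc(OCOC)c2)c([Li])c1OCOC | intermediate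
16 | 2-({1-[3,5-bis(methoxymethoxy)phenyl]ethenyl}oxy)-5-[(2E)-3,7-dimethylocta-2,6-dien-1-yl]-4,6-bis(methoxymethoxy)benzaldehyde | CC(C)=CCC/C(C)=C/Cc1c(OCOC)cc(OC(=C)c2cc(OCOC)cc(OCOC)c2)c(C=O)c1OCOC | intermediate
17 | (2S)-2-[3,5-bis(methoxymethoxy)phenyl]-6-[(2E)-3,7-dimethylocta-2,6-dien-1-yl]-5,7-bis(methoxymethoxy)-2,3-dihydro-4H-chromen-4-one | CC(C)=CCC/C(C)=C/Cc1c(OCOC)cc2c(c1OCOC)C(=O)C[C@@H](c1cc(OCOC)cc(OCOC)c1)O2 | intermediate
18 | schizolaenone C, (2S)-2-(3,5-dihydroxyphenyl)-6-[(2E)-3,7-dimethylocta-2,6-dien-1-yl]-5,7-dihydroxy-2,3-dihydro-4H-chromen-4-one | CC(C)=CCC/C(C)=C/Cc1c(O)cc2c(c1O)C(=O)C[C@@H](c1cc(O)cc(O)c1)O2 | target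

## Step count and risk

Total: 11 steps. Longest linear sequence: 10 steps (steps 1–5 and 7–11 from phloroglucinol); step 6 is a one-step side branch.

**Step 10 (key step, the proposed new method).**
- What may go wrong: poor facial selectivity in the hydride insertion, because no ligand has been tuned for an aryl- and oxygen-substituted alkene carbon.
- Also possible: decarbonylation of the hindered acyl hydride, which would convert the catalyst into an inactive carbonyl complex; exo closure to a 2-methylbenzofuranone; β-aryloxide elimination from the alkyl rhodium intermediate, in which the C2–O1 bond is β to the metal; and hydrolysis of the enol ether by traces of acid and water.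
- Fallback (known chemistry, from 9 back to 17):
  - The sodium phenoxide of 9 (NaH) would undergo bromine–lithium exchange (t-BuLi, THF, −78 °C) and acylation with N-methoxy-N-methylacetamide to give 1-[5-geranyl-2-hydroxy-4,6-bis(methoxymethoxy)phenyl]ethan-1-one F1.
  - Condensation with N,N-dimethylformamide dimethyl acetal would give the enaminone (2E)-3-(dimethylamino)-1-[5-geranyl-2-hydroxy-4,6-bis(methoxymethoxy)phenyl]prop-2-en-1-one F2, which should close on brief warming in acetic acid to 6-geranyl-5,7-bis(methoxymethoxy)-4H-chromen-4-one F3.
  - In parallel, 5-bromoresorcinol would be protected (MOMCl, i-Pr2NEt) to 1-bromo-3,5-bis(methoxymethoxy)benzene F4 and converted (n-BuLi, then B(OMe)3, then water) into [3,5-bis(methoxymethoxy)phenyl]boronic acid F5.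
  - Enantioselective conjugate addition of F5 to F3 with Pd(OCOCF3)2 and a chiral pyridine–oxazoline ligand, a known route to 2-aryl chromanones, would rejoin the route at 17.

**Step 5.**
- What may go wrong: attack of the brominating agent on the 2,3-alkene of the chain with capture of the bromonium ion by a flanking acetal oxygen, or a second bromination of the very electron-rich ring.
- Fallback (from 8 back to 9): 8 would be converted (ClCONEt2, NaH) into 4-geranyl-3,5-bis(methoxymethoxy)phenyl diethylcarbamate F6. Carbamate-directed ortho-lithiation (s-BuLi, TMEDA, THF, −78 °C) and quench with 1,2-dibromotetrafluoroethane would give 2-bromo-4-geranyl-3,5-bis(methoxymethoxy)phenyl diethylcarbamate F7, with no electrophilic bromine near the alkenes. Hydrolysis (KOH, EtOH, reflux) would return 9.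

**Step 11.**
- What may go wrong: acid-promoted cyclisation of the chain onto the freed C5 or C7 hydroxyl, or incomplete removal of the less labile acetals if the acid is kept mild.
- Fallback (from 17 back to 18): TMSOTf and 2,2'-bipyridyl in CH2Cl2 at 0 °C convert aryl MOM ethers into trimethylsilyl ethers through pyridinium intermediates without free acid. This would give (2S)-6-geranyl-5,7,3',5'-tetrakis(trimethylsilyloxy)flavanone F8, which water hydrolyses to 18.

**Step 3.**
- What may go wrong: allylic transposition (attack at the tertiary terminus of the geranyl unit) or erosion of the E geometry in the copper-mediated allylation.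
- Fallback (from 3 back to 7): aryllithium 5 would be transmetalated with ZnCl2 to {2,6-bis(methoxymethoxy)-4-[(triisopropylsilyl)oxy]phenyl}zinc chloride F9 and coupled with 4 under Pd(PPh3)4 catalysis (Negishi coupling), which joins aryl groups to the primary terminus of allylic halides with retention of alkene geometry.

## Further compounds

F1 | step 10 | 1-[5-[(2E)-3,7-dimethylocta-2,6-dien-1-yl]-2-hydroxy-4,6-bis(methoxymethoxy)phenyl]ethan-1-one | CC(C)=CCC/C(C)=C/Cc1c(OCOC)cc(O)c(C(C)=O)c1OCOC
F2 | step 10 | (2E)-3-(dimethylamino)-1-[5-[(2E)-3,7-dimethylocta-2,6-dien-1-yl]-2-hydroxy-4,6-bis(methoxymethoxy)phenyl]prop-2-en-1-one | CC(C)=CCC/C(C)=C/Cc1c(OCOC)cc(O)c(C(=O)/C=C/N(C)C)c1OCOC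
F3 | step 10 | 6-[(2E)-3,7-dimethylocta-2,6-dien-1-yl]-5,7-bis(methoxymethoxy)-4H-chromen-4-one | CC(C)=CCC/C(C)=C/Cc1c(OCOC)cc2occc(=O)c2c1OCOC
F4 | step 10 | 1-bromo-3,5-bis(methoxymethoxy)benzene | COCOc1cc(Br)cc(OCOC)c1
F5 | step 10 | [3,5-bis(methoxymethoxy)phenyl]boronic acid | COCOc1cc(OCOC)cc(B(O)O)c1
F6 | step 5 | 4-[(2E)-3,7-dimethylocta-2,6-dien-1-yl]-3,5-bis(methoxymethoxy)phenyl diethylcarbamate | CCN(CC)C(=O)Oc1cc(OCOC)c(C/C=C(\C)CCC=C(C)C)c(OCOC)c1
F7 | step 5 | 2-bromo-4-[(2E)-3,7-dimethylocta-2,6-dien-1-yl]-3,5-bis(methoxymethoxy)phenyl diethylcarbamate | CCN(CC)C(=O)Oc1cc(OCOC)c(C/C=C(\C)CCC=C(C)C)c(OCOC)c1Br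
F8 | step 11 | (2S)-2-[3,5-bis(trimethylsilyloxy)phenyl]-6-[(2E)-3,7-dimethylocta-2,6-dien-1-yl]-5,7-bis(trimethylsilyloxy)-2,3-dihydro-4H-chromen-4-one | CC(C)=CCC/C(C)=C/Cc1c(O[Si](C)(C)C)cc2c(c1O[Si](C)(C)C)C(=O)C[C@@H](c1cc(O[Si](C)(C)C)cc(O[Si](C)(C)C)c1)O2
F9 | step 3 | {2,6-bis(methoxymethoxy)-4-[(triisopropylsilyl)oxy]phenyl}zinc chloride | Cl[Zn]c1c(OCOC)cc(O[Si](C(C)C)(C(C)C)C(C)C)cc1OCOC
A1 | alternative 1 | (2S)-2-[3,5-bis(tert-butyldimethylsilyloxy)phenyl]-6-[(2E)-3,7-dimethylocta-2,6-dien-1-yl]-5-hydroxy-7-(triisopropylsilyloxy)-2,3-dihydro-4H-chromen-4-one | CC(C)=CCC/C(C)=C/Cc1c(O[Si](C(C)C)(C(C)C)C(C)C)cc2c(c1O)C(=O)C[C@@H](c1cc(O[Si](C)(C)C(C)(C)C)cc(O[Si](C)(C)C(C)(C)C)c1)O2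
A2 | alternative 1 | (2S)-2-[3,5-bis(tert-butyldimethylsilyloxy)phenyl]-6-(2-diazoacetyl)-2,3-dihydro-4H-pyran-4-one | [N-]=[N+]=CC(=O)C1=CC(=O)C[C@@H](c2cc(O[Si](C)(C)C(C)(C)C)cc(O[Si](C)(C)C(C)(C)C)c2)O1
A3 | alternative 1 | {[(4E)-5,9-dimethyldeca-4,8-dien-1-yn-1-yl]oxy}triisopropylsilane | CC(C)=CCC/C(C)=C/CC#CO[Si](C(C)C)(C(C)C)C(C)C
A4 | alternative 2 | (2S,4S)-2-[3,5-bis(methoxymethoxy)phenyl]-6-[(2E)-3,7-dimethylocta-2,6-dien-1-yl]-5,7-bis(methoxymethoxy)-3,4-dihydro-2H-chromen-4-ol | CC(C)=CCC/C(C)=C/Cc1c(OCOC)cc2c(c1OCOC)[C@@H](O)C[C@@H](c1cc(OCOC)cc(OCOC)c1)O2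
A5 | alternative 2 | 2-[(1S,3S)-3-[3,5-bis(methoxymethoxy)phenyl]-1,3-dihydroxypropyl]-4-[(2E)-3,7-dimethylocta-2,6-dien-1-yl]-3,5-bis(methoxymethoxy)phenyl trifluoromethanesulfonate | CC(C)=CCC/C(C)=C/Cc1c(OCOC)cc(OS(=O)(=O)C(F)(F)F)c(c1OCOC)[C@@H](O)C[C@H](O)c1cc(OCOC)cc(OCOC)c1
A6 | alternative 3 | (2S)-2-[3,5-bis(tert-butyldimethylsilyloxy)phenyl]-5,7-bis(tert-butyldimethylsilyloxy)-6-[(2E)-3,7-dimethylocta-2,6-dien-1-yl]-2,3-dihydro-4H-chromen-4-one | CC(C)=CCC/C(C)=C/Cc1c(O[Si](C)(C)C(C)(C)C)cc2c(c1O[Si](C)(C)C(C)(C)C)C(=O)C[C@@H](c1cc(O[Si](C)(C)C(C)(C)C)cc(O[Si](C)(C)C(C)(C)C)c1)O2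
A7 | alternative 3 | 1-[2-{[3,5-bis(tert-butyldimethylsilyloxy)phenyl]methoxy}-4,6-bis(tert-butyldimethylsilyloxy)-5-[(2E)-3,7-dimethylocta-2,6-dien-1-yl]phenyl]-2-diazoethan-1-one | CC(C)=CCC/C(C)=C/Cc1c(O[Si](C)(C)C(C)(C)C)cc(OCc2cc(O[Si](C)(C)C(C)(C)C)cc(O[Si](C)(C)C(C)(C)C)c2)c(C(=O)C=[N+]=[N-])c1O[Si](C)(C)C(C)(C)C
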